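**Strategy.** Everything rests on cutting the bond between the quaternary lactone carbon (C5 of the furan-2(5H)-one ring) and its benzylic CH2. Two features are exploited: C5 is α to the methyl ester and vinylogously γ to the lactone carbonyl C2 through C3=C4, so its anion is an aromatic 2-oxidofuran; and the benzylic carbon sits para to the phenolic OH of the prenylated ring, so that half is a latent para-quinone methide. One catalytic asymmetric vinylogous 1,6-addition joins the two unprotected halves, sets the (R) quaternary centre, rearomatises the cyclohexadienone and gives the target directly. The electrophilic precursor is a 4-methylidenecyclohexadienone released in situ from a benzylic sulfone.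

Key step: step 7

Remarks on the chemistry:
- Furan-2(5H)-one numbering is used in the text: O1, C2 lactone carbonyl, C3 (OMe), C4 (aryl), C5 (quaternary carbon).
- Compounds 4, 5 and 6 are racemic at C5; this centre is erased on deprotonation in step 7.
- The catalyst enantiomer used in step 7 is the one that leaves the Si face of C5 of the anion open. Both catalyst enantiomers are commercial, and the sense of induction is to be established on the first run.

**Step 1**
Reactants: 1 4-hydroxyphenylpyruvic acid
Product: 2 methyl 4-hydroxyphenylpyruvate
Conditions: MeOH, TMSCl (cat.), rt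
Reagents that add atoms: methanol, CO
Why: Fischer esterification of the α-keto acid with HCl formed in situ, which leaves the phenol and the enolisable ketone untouched.

**Step 2**
Reactants: 2 methyl 4-hydroxyphenylpyruvate; 3 methyl glyoxylate
Product: 5 racemic methyl 4-hydroxy-3-(4-hydroxyphenyl)-5-oxo-2,5-dihydrofuran-2-carboxylate, via acyclic aldol adduct 4 (not isolated)
Conditions: 3 (2.5 equiv), Et3N (1.1 equiv), THF, 0 °C → rt; 1 M HCl work-up
Reagents that add atoms: none
Why: Crossed aldol addition of the benzylic enolate carbon of the arylpyruvate to the much more electrophilic glyoxylate aldehyde (used in excess to outrun self-aldol dimerisation), then lactonisation of the new secondary hydroxyl onto the activated α-keto ester and enolisation to the isotetronic acid (aldol–lactonisation cascade).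

**Step 3**
Reactants: 5 racemic methyl 4-hydroxy-3-(4-hydroxyphenyl)-5-oxo-2,5-dihydrofuran-2-carboxylate
Product: 6 racemic methyl 3-(4-hydroxyphenyl)-4-methoxy-5-oxo-2,5-dihydrofuran-2-carboxylate
Conditions: TMSCHN2 (1.05 equiv), PhMe–MeOH 4:1, 0 °C
Reagents that add atoms: trimethylsilyldiazomethane, C[Si](C)(C)C=[N+]=[N-]
Why: Diazoalkane O-methylation, in which the isotetronic enol OH, expected to be clearly more acidic than the phenol, protonates the reagent and the ion pair collapses at oxygen, while the phenol and the C5–H carbon acid should not react with one equivalent at 0 °C.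

**Step 4**
Reactants: 7 4-hydroxybenzaldehyde; 8 prenyl bromide (1-bromo-3-methylbut-2-ene)
Product: 9 4-hydroxy-3-(3-methylbut-2-en-1-yl)benzaldehyde
Conditions: KOH (aq., 1.1 equiv), 8 (1.1 equiv), rt; chromatography
Reagents that add atoms: none
Why: Phenoxide ortho-C-allylation in water, where hydrogen bonding to the phenoxide oxygen disfavours O-alkylation and the blocked para position leaves only the ortho carbon; O-prenyl ether and doubly alkylated material are removed by chromatography.

**Step 5**
Reactants: 9 4-hydroxy-3-(3-methylbut-2-en-1-yl)benzaldehyde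
Product: 10 4-(hydroxymethyl)-2-(3-methylbut-2-en-1-yl)phenol
Conditions: NaBH4, MeOH, 0 °C
Reagents that add atoms: none
Why: Chemoselective borohydride reduction of the aldehyde; the trisubstituted alkene and the phenol are inert.

**Step 6**
Reactants: 10 4-(hydroxymethyl)-2-(3-methylbut-2-en-1-yl)phenol
Product: 11 4-[(4-methylphenyl)sulfonylmethyl]-2-(3-methylbut-2-en-1-yl)phenol
Conditions: p-TolSO2H (1.3 equiv), CH2Cl2, rt
Reagents that add atoms: p-toluenesulfinic acid, Cc1ccc(cc1)S(=O)O
Why: SN1-type substitution of the para-hydroxybenzylic alcohol (ionisation assisted by the para-OH) with S-alkylation of the soft sulfinate to the stable sulfone, under an acid that should be too weak to protonate the prenyl alkene.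

**Step 7**
Reactants: 6 racemic methyl 3-(4-hydroxyphenyl)-4-methoxy-5-oxo-2,5-dihydrofuran-2-carboxylate; 11 4-[(4-methylphenyl)sulfonylmethyl]-2-(3-methylbut-2-en-1-yl)phenol
Product: 13 target, via para-quinone methide 12 (not isolated)
Conditions: chiral 4,4-dibutyl-2,6-bis(3,4,5-trifluorophenyl)-4,5-dihydro-3H-dinaphtho[2,1-c:1',2'-e]azepinium bromide (10 mol%, enantiomer chosen for the configuration of 13), K2CO3 (solid, 2.5 equiv), PhMe, 0 °C, slow addition of 11 (1.3 equiv); aq. NH4Cl
Reagents that add atoms: none
Why: K2CO3 converts sulfone 11 into its phenoxide, which expels p-toluenesulfinate (1,6-elimination) to give quinone methide 12, while racemic 6 is deprotonated at C5 to a planar, 6π-aromatic 2-oxidofuran that enters toluene as an ion pair with the chiral ammonium cation, adds through C5 to the exocyclic methylene of 12 (vinylogous 1,6-conjugate addition) and so rearomatises the cyclohexadienone to the phenol. The closest known reaction type is the catalytic asymmetric 1,6-addition of stabilised carbon nucleophiles (β-keto esters, butenolides, oxindoles) to para-quinone methides released in situ from para-hydroxybenzyl sulfones under chiral phase-transfer catalysis. No ring is closed; the only ring event is the aromatisation of the six-membered ring of 12, which makes the addition irreversible. The new C5 stereocentre is controlled by the catalyst alone: the binaphthyl cation shields one face of the ion-paired anion so that 12 approaches the Si face of C5 (O1 > CO2Me > C4), which gives (R), and both enantiomers of 6 converge on the same anion. The step needs site selectivity (C5 over C3 and over oxygen), chemoselectivity (carbanion over phenoxide oxygen) and enantioface selectivity: C5 is both the ester α-carbon and the γ-terminus of the dienolate, C3 is blocked by its methoxy group and attack there would break the lactone conjugation, and the soft quinone methide terminus prefers the soft carbon site. The C5–H acid is expected to be more acidic than the phenols and so to be the anion paired with the catalyst, while reversible sulfinate re-addition to 12 and slow addition of 11 keep the quinone methide concentration low and limit oligomerisation.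

**Compound list**
1 | 4-hydroxyphenylpyruvic acid | O=C(O)C(=O)Cc1ccc(O)cc1 | starting material
2 | methyl 4-hydroxyphenylpyruvate (drawn as keto tautomer) | COC(=O)C(=O)Cc1ccc(O)cc1 | intermediate
3 | methyl glyoxylate | COC(=O)C=O | starting material
4 | dimethyl 2-hydroxy-3-(4-hydroxyphenyl)-4-oxopentanedioate (acyclic aldol adduct, racemic) | COC(=O)C(O)C(c1ccc(O)cc1)C(=O)C(=O)OC | intermediate (not isolated)
5 | racemic methyl 4-hydroxy-3-(4-hydroxyphenyl)-5-oxo-2,5-dihydrofuran-2-carboxylate | COC(=O)C1OC(=O)C(O)=C1c1ccc(O)cc1 | intermediate
6 | racemic methyl 3-(4-hydroxyphenyl)-4-methoxy-5-oxo-2,5-dihydrofuran-2-carboxylate | COC(=O)C1OC(=O)C(OC)=C1c1ccc(O)cc1 | intermediate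
7 | 4-hydroxybenzaldehyde | O=Cc1ccc(O)cc1 | starting material
8 | prenyl bromide (1-bromo-3-methylbut-2-ene) | CC(C)=CCBr | starting material
9 | 4-hydroxy-3-(3-methylbut-2-en-1-yl)benzaldehyde | CC(C)=CCc1cc(C=O)ccc1O | intermediate
10 | 4-(hydroxymethyl)-2-(3-methylbut-2-en-1-yl)phenol | CC(C)=CCc1cc(CO)ccc1O | intermediate
11 | 4-[(4-methylphenyl)sulfonylmethyl]-2-(3-methylbut-2-en-1-yl)phenol | Cc1ccc(cc1)S(=O)(=O)Cc1ccc(O)c(CC=C(C)C)c1 | intermediate
12 | 4-methylidene-2-(3-methylbut-2-en-1-yl)cyclohexa-2,5-dien-1-one (para-quinone methide) | C=C1C=CC(=O)C(CC=C(C)C)=C1 | intermediate (not isolated)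
13 | methyl (2R)-2-{[4-hydroxy-3-(3-methylbut-2-en-1-yl)phenyl]methyl}-3-(4-hydroxyphenyl)-4-methoxy-5-oxo-2,5-dihydrofuran-2-carboxylate | COC(=O)[C@]1(Cc2ccc(O)c(CC=C(C)C)c2)OC(=O)C(OC)=C1c1ccc(O)cc1 | target

**Step count.** Total: 7 steps. Longest linear sequence: 4 steps (1, 2, 3, 7 or 4, 5, 6, 7).

**Steps most likely to fail**

1. Step 7. The transient quinone methide may be consumed by self-condensation or by phenoxide oxygen faster than by the ion-paired carbanion, or an addition outside the chiral ion pair may erode facial selectivity. The fallback is a classical asymmetric phase-transfer SN2 benzylation with a stable benzylic bromide and all phenols silylated; it sets out from 6 and 9 and comes back at 13. From 6, TBSCl and imidazole in DMF should give the aryl silyl ether F1. From 9, TBSCl and imidazole should give the silylated aldehyde F2, NaBH4 in MeOH the benzylic alcohol F3, and CBr4/PPh3 in CH2Cl2 the benzylic bromide F4. F1 would then be alkylated at C5 with F4 under the same chiral ammonium catalyst (in the handedness that delivers the drawn configuration; solid K2CO3, PhMe, −20 °C) to the bis-silyl ether F5, and TBAF buffered with AcOH in THF at 0 °C would release 13.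

2. Step 6. Acid-promoted ionisation may lead to Friedel–Crafts self-condensation of the hydroxybenzyl cation with a second phenol ring, or to cyclisation of the prenyl group onto the phenol oxygen, instead of clean capture by sulfinate. The fallback avoids acid altogether; it sets out from 10 and comes back at 12. A lipase (immobilised Candida antarctica lipase B, vinyl acetate, MTBE, rt) should acetylate the primary benzylic hydroxyl and not the phenol, giving the benzylic acetate F6. Under the base of step 7, F6 should lose acetate from its phenoxide to give the same quinone methide 12.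

3. Step 4. O-alkylation and double alkylation may outcompete mono ortho-C-alkylation, so that little mono-C-prenyl phenol is formed and separation becomes laborious. The fallback installs the prenyl group by a sigmatropic shift; it sets out from 7 and comes back at 9. O-Alkylation of 7 with 3-chloro-3-methylbut-1-yne (DBU, CuCl2 cat., MeCN, 0 °C) should give the aryl 1,1-dimethylpropargyl ether F7. Semihydrogenation (H2, Pb-poisoned Pd/CaCO3, quinoline, EtOAc) should give the aryl 1,1-dimethylallyl ether F8. Heating F8 (PhNEt2, about 180 °C) should give 9 by aromatic Claisen rearrangement to the ortho position and tautomerisation.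

**Further compounds**
F1 | step 7 | racemic methyl 3-[4-(tert-butyldimethylsilyloxy)phenyl]-4-methoxy-5-oxo-2,5-dihydrofuran-2-carboxylate | COC(=O)C1OC(=O)C(OC)=C1c1ccc(O[Si](C)(C)C(C)(C)C)cc1
F2 | step 7 | 4-(tert-butyldimethylsilyloxy)-3-(3-methylbut-2-en-1-yl)benzaldehyde | CC(C)=CCc1cc(C=O)ccc1O[Si](C)(C)C(C)(C)C
F3 | step 7 | [4-(tert-butyldimethylsilyloxy)-3-(3-methylbut-2-en-1-yl)phenyl]methanol | CC(C)=CCc1cc(CO)ccc1O[Si](C)(C)C(C)(C)C
F4 | step 7 | [4-(bromomethyl)-2-(3-methylbut-2-en-1-yl)phenoxy](tert-butyl)dimethylsilane | CC(C)=CCc1cc(CBr)ccc1O[Si](C)(C)C(C)(C)C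
F5 | step 7 | methyl (2R)-2-{[4-(tert-butyldimethylsilyloxy)-3-(3-methylbut-2-en-1-yl)phenyl]methyl}-3-[4-(tert-butyldimethylsilyloxy)phenyl]-4-methoxy-5-oxo-2,5-dihydrofuran-2-carboxylate | COC(=O)[C@]1(Cc2ccc(O[Si](C)(C)C(C)(C)C)c(CC=C(C)C)c2)OC(=O)C(OC)=C1c1ccc(O[Si](C)(C)C(C)(C)C)cc1
F6 | step 6 | [4-hydroxy-3-(3-methylbut-2-en-1-yl)phenyl]methyl acetate | CC(=O)OCc1ccc(O)c(CC=C(C)C)c1
F7 | step 4 | 4-[(2-methylbut-3-yn-2-yl)oxy]benzaldehyde | CC(C)(C#C)Oc1ccc(C=O)cc1
F8 | step 4 | 4-[(2-methylbut-3-en-2-yl)oxy]benzaldehyde | CC(C)(C=C)Oc1ccc(C=O)cc1
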